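The route rests on cutting the C2–C3 bond of the dihydrofuran ring (benzofuran numbering). C3 is a bare benzylic CH2 on C3a and C2 is a methine on O1. C3 can therefore start as an aryl carbene carbon and C2 as the OCH2 of an aryl alkyl ether. A single 1,5 C–H insertion on the chiral dirhodium carboxylate Rh2(S-PTAD)4 forms C2–C3, closes the five-membered ring and sets the only stereocentre, C2, as (R). The precursor is a phenyldiazomethane with both ortho positions oxygenated: one oxygen carries CH2C(CH3)2OSiEt3, the other Si(iPr)3. Desilylation, C5 formylation, conversion into the methyl ketone and Claisen–Schmidt condensation finish the chalcone.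

Key step: step 5

Assumption: the sense of induction of Rh2(S-PTAD)4, dirhodium tetrakis[(S)-(1-adamantyl)(N-phthalimido)acetate], cannot be predicted safely for a carbene bearing only aryl and hydrogen. The S catalyst is written here, and the equally available Rh2(R-PTAD)4 is to be used if a trial run shows the opposite sense.

Step 1
Reactants: 1 2,6-dihydroxybenzaldehyde; 2 2,2-dimethyloxirane (1.2 equiv)
Product: 3 2-hydroxy-6-(2-hydroxy-2-methylpropoxy)benzaldehyde
Conditions: K2CO3 (0.3 equiv), DMF, sealed tube, 90 °C
Reagents that add atoms: none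
Why: Base-catalysed phenol–epoxide ring opening (SN2 at the unhindered CH2 terminus) should stop at the mono-ether because, with substoichiometric base, the more acidic 1 remains the main phenoxide in solution while the surviving OH of 3 is locked in a hydrogen bond to the aldehyde.

Step 2
Reactants: 3 2-hydroxy-6-(2-hydroxy-2-methylpropoxy)benzaldehyde
Product: 5 2-{2-methyl-2-[(triethylsilyl)oxy]propoxy}-6-{[tri(propan-2-yl)silyl]oxy}benzaldehyde, via mono-silyl ether 4 (not isolated)
Conditions: iPr3SiOTf (1.05 equiv), 2,6-lutidine (3 equiv), CH2Cl2, −78 to 0 °C; then Et3SiOTf (1.3 equiv), 0 °C to rt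
Reagents that add atoms: triisopropylsilyl triflate, CC(C)[Si](C(C)C)(C(C)C)OS(=O)(=O)C(F)(F)F; triethylsilyl triflate, CC[Si](CC)(CC)OS(=O)(=O)C(F)(F)F
Why: Silyl triflate/2,6-lutidine O-silylation run sequentially: the bulky iPr3SiOTf should take only the phenol, since tertiary alcohols resist it at low temperature, and the smaller Et3SiOTf then caps the tertiary alcohol, the non-enolisable aldehyde being recovered unchanged on aqueous work-up.

Step 3
Reactants: 5 2-{2-methyl-2-[(triethylsilyl)oxy]propoxy}-6-{[tri(propan-2-yl)silyl]oxy}benzaldehyde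
Product: 6 (E)-hydrazone of 5, (E)-[2-{2-methyl-2-[(triethylsilyl)oxy]propoxy}-6-{[tri(propan-2-yl)silyl]oxy}benzylidene]hydrazine
Conditions: N2H4·H2O (10 equiv), EtOH, rt; extractive work-up, used crude
Reagents that add atoms: hydrazine (as the hydrate), NN
Why: Hydrazone formation by condensation, in which the large excess of hydrazine and the two ortho substituents should hold back azine formation, both silyl ethers being hindered enough to resist the reagent at room temperature.

Step 4
Reactants: 6 (E)-hydrazone of 5
Product: 7 {2-(diazomethyl)-3-[2-methyl-2-(triethylsilyloxy)propoxy]phenoxy}tri(propan-2-yl)silane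
Conditions: activated MnO2 (8 equiv), MgSO4, CH2Cl2, 0 °C, dark; cold filtration through Celite under argon, solution kept cold, never concentrated, used at once
Reagents that add atoms: none
Why: Dehydrogenation of an N-unsubstituted hydrazone with MnO2 is a standard preparation of aryl-substituted diazoalkanes, the silyl ethers are inert to it, and MgSO4 takes up the water that would otherwise quench the carbene in step 5.

Step 5
Reactants: 7 {2-(diazomethyl)-3-[2-methyl-2-(triethylsilyloxy)propoxy]phenoxy}tri(propan-2-yl)silane
Product: 8 triethyl({2-[(2R)-4-{[tri(propan-2-yl)silyl]oxy}-2,3-dihydro-1-benzofuran-2-yl]propan-2-yl}oxy)silane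
Conditions: Rh2(S-PTAD)4 (1 mol %), 4 Å MS, CH2Cl2, 0 °C, cold solution of 7 added by syringe pump over 6 h, high dilution
Reagents that add atoms: none
Why: Proposed new method: the nucleophilic diazo carbon of 7 binds an axial site of the divalent-rhodium dimer, N2 leaves, and the electrophilic rhodium aryl carbene (which has no β-hydrogen and so cannot escape by a 1,2-shift) takes up a C–H bond of the O1 methylene through a concerted but asynchronous, hydride-shift-like three-centre transition state in which the O1 lone pair stabilises the developing positive charge. The closest known reaction type is the enantioselective intramolecular insertion of diaryl and aryl/alkyl rhodium carbenes, made by the same hydrazone/MnO2 sequence, into ortho-alkoxy C–H bonds to give 2,3-disubstituted dihydrobenzofurans, and what has not been shown is a carbene that carries only an aryl group and hydrogen. The dihydrofuran ring (O1–C2–C3–C3a–C7a) closes by 1,5-insertion through a five-membered cyclic transition state with C2–C3 as the ring-closing bond. C2 is set by catalyst control alone: the chiral pocket built by the four N-phthaloyl-adamantylglycinate ligands must make the carbene take the pro-R hydrogen of the OCH2 group, and insertion with retention then gives (R). Site selectivity is secured by the substrate, because only the O1 methylene offers a C–H bond five atoms from the carbene carbon, the OSi(iPr)3 group places silicon there and has its nearest C–H bonds six and seven atoms away without lone-pair activation, and the tertiary hydroxyl is capped as its Et3Si ether so that O–H insertion is excluded. Azine and stilbene formation, both second order in diazo-derived species, should be held down by the two ortho substituents, high dilution and slow addition.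

Step 6
Reactants: 8 triethyl({2-[(2R)-4-{[tri(propan-2-yl)silyl]oxy}-2,3-dihydro-1-benzofuran-2-yl]propan-2-yl}oxy)silane
Product: 9 (2R)-2-(2-hydroxypropan-2-yl)-2,3-dihydro-1-benzofuran-4-ol
Conditions: Bu4NF (3 equiv), THF, 0 °C to rt; aq NH4Cl
Reagents that add atoms: none
Why: Fluoride-mediated desilylation driven by Si–F bond formation should free the phenol and the tertiary alcohol together, and C2 cannot epimerise because its hydrogen is not acidic.

Step 7
Reactants: 9 (2R)-2-(2-hydroxypropan-2-yl)-2,3-dihydro-1-benzofuran-4-ol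
Product: 11 (2R)-4-hydroxy-2-(2-hydroxypropan-2-yl)-2,3-dihydro-1-benzofuran-5-carbaldehyde, via hydroxymethylphenol 10 (not isolated)
Conditions: MgCl2 (3 equiv), Et3N (6 equiv), (CH2O)n (8 equiv), MeCN, reflux; cold 1 M HCl work-up
Reagents that add atoms: paraformaldehyde (reacts as formaldehyde), C=O
Why: Casnati–Skattebøl ortho-formylation: the magnesium phenolate of the C4 oxygen delivers formaldehyde through a chelated six-membered transition state to an ortho carbon only, C3a is blocked so C5 is the sole site and C7 is never reached, and a second formaldehyde oxidises the benzylic alkoxide of 10 by hydride transfer.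

Step 8
Reactants: 11 (2R)-4-hydroxy-2-(2-hydroxypropan-2-yl)-2,3-dihydro-1-benzofuran-5-carbaldehyde
Product: 12 (2R)-5-(1-hydroxyethyl)-2-(2-hydroxypropan-2-yl)-2,3-dihydro-1-benzofuran-4-ol (both carbinol epimers)
Conditions: MeMgBr (4 equiv), THF, −20 to 0 °C; aq NH4Cl at 0 °C, used crude
Reagents that add atoms: methylmagnesium bromide, C[Mg]Br
Why: Grignard addition to the aldehyde after the two OH groups have consumed two equivalents of reagent, the new carbinol centre forming without control, which does not matter because step 9 removes it.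

Step 9
Reactants: 12 (2R)-5-(1-hydroxyethyl)-2-(2-hydroxypropan-2-yl)-2,3-dihydro-1-benzofuran-4-ol
Product: 13 1-[(2R)-4-hydroxy-2-(2-hydroxypropan-2-yl)-2,3-dihydro-1-benzofuran-5-yl]ethan-1-one
Conditions: activated MnO2 (15 equiv), CH2Cl2, rt
Reagents that add atoms: none
Why: MnO2 oxidation of an activated benzylic alcohol under neutral conditions should give the hydrogen-bonded ortho-hydroxyaryl ketone, the tertiary alcohol being unable to react.

Step 10
Reactants: 13 1-[(2R)-4-hydroxy-2-(2-hydroxypropan-2-yl)-2,3-dihydro-1-benzofuran-5-yl]ethan-1-one; 14 2,2-dimethyl-2H-chromene-6-carbaldehyde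
Product: 16 (2E)-3-(2,2-dimethyl-2H-chromen-6-yl)-1-[(2R)-4-hydroxy-2-(2-hydroxypropan-2-yl)-2,3-dihydro-1-benzofuran-5-yl]prop-2-en-1-one, via aldol adduct 15 (not isolated)
Conditions: KOH (10 equiv), EtOH–H2O, rt, 24–48 h; 1 M HCl to pH 5 at 0 °C
Reagents that add atoms: none
Why: Claisen–Schmidt condensation: the methyl ketone enolate adds to the non-enolisable aldehyde 14 and E1cB loss of hydroxide from 15 gives the conjugated (E)-enone under thermodynamic control, the phenoxide form disfavouring closure to the flavanone and C2 being configurationally inert to base.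

Compound list
1 | 2,6-dihydroxybenzaldehyde | O=Cc1c(O)cccc1O | starting material
2 | 2,2-dimethyloxirane | CC1(C)CO1 | starting material
3 | 2-hydroxy-6-(2-hydroxy-2-methylpropoxy)benzaldehyde | O=Cc1c(O)cccc1OCC(C)(C)O | intermediate
4 | 2-(2-hydroxy-2-methylpropoxy)-6-{[tri(propan-2-yl)silyl]oxy}benzaldehyde | O=Cc1c(OCC(C)(C)O)cccc1O[Si](C(C)C)(C(C)C)C(C)C | intermediate
5 | 2-{2-methyl-2-[(triethylsilyl)oxy]propoxy}-6-{[tri(propan-2-yl)silyl]oxy}benzaldehyde | O=Cc1c(OCC(C)(C)O[Si](CC)(CC)CC)cccc1O[Si](C(C)C)(C(C)C)C(C)C | intermediate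
6 | (E)-[2-{2-methyl-2-[(triethylsilyl)oxy]propoxy}-6-{[tri(propan-2-yl)silyl]oxy}benzylidene]hydrazine | N/N=C/c1c(OCC(C)(C)O[Si](CC)(CC)CC)cccc1O[Si](C(C)C)(C(C)C)C(C)C | intermediate
7 | {2-(diazomethyl)-3-[2-methyl-2-(triethylsilyloxy)propoxy]phenoxy}tri(propan-2-yl)silane | [N-]=[N+]=Cc1c(OCC(C)(C)O[Si](CC)(CC)CC)cccc1O[Si](C(C)C)(C(C)C)C(C)C | intermediate
8 | triethyl({2-[(2R)-4-{[tri(propan-2-yl)silyl]oxy}-2,3-dihydro-1-benzofuran-2-yl]propan-2-yl}oxy)silane | CC[Si](CC)(CC)OC(C)(C)[C@H]1Cc2c(O[Si](C(C)C)(C(C)C)C(C)C)cccc2O1 | intermediate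
9 | (2R)-2-(2-hydroxypropan-2-yl)-2,3-dihydro-1-benzofuran-4-ol | CC(C)(O)[C@H]1Cc2c(O)cccc2O1 | intermediate
10 | (2R)-5-(hydroxymethyl)-2-(2-hydroxypropan-2-yl)-2,3-dihydro-1-benzofuran-4-ol | CC(C)(O)[C@H]1Cc2c(O)c(CO)ccc2O1 | intermediate
11 | (2R)-4-hydroxy-2-(2-hydroxypropan-2-yl)-2,3-dihydro-1-benzofuran-5-carbaldehyde | CC(C)(O)[C@H]1Cc2c(O)c(C=O)ccc2O1 | intermediate
12 | (2R)-5-(1-hydroxyethyl)-2-(2-hydroxypropan-2-yl)-2,3-dihydro-1-benzofuran-4-ol, both carbinol epimers | CC(O)c1ccc2c(c1O)C[C@H](C(C)(C)O)O2 | intermediate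
13 | 1-[(2R)-4-hydroxy-2-(2-hydroxypropan-2-yl)-2,3-dihydro-1-benzofuran-5-yl]ethan-1-one | CC(=O)c1ccc2c(c1O)C[C@H](C(C)(C)O)O2 | intermediate
14 | 2,2-dimethyl-2H-chromene-6-carbaldehyde | CC1(C)C=Cc2cc(C=O)ccc2O1 | starting material
15 | 3-(2,2-dimethyl-2H-chromen-6-yl)-3-hydroxy-1-[(2R)-4-hydroxy-2-(2-hydroxypropan-2-yl)-2,3-dihydro-1-benzofuran-5-yl]propan-1-one, both carbinol epimers | CC1(C)C=Cc2cc(C(O)CC(=O)c3ccc4c(c3O)C[C@H](C(C)(C)O)O4)ccc2O1 | intermediate
16 | (2E)-3-(2,2-dimethyl-2H-chromen-6-yl)-1-[(2R)-4-hydroxy-2-(2-hydroxypropan-2-yl)-2,3-dihydro-1-benzofuran-5-yl]prop-2-en-1-one | CC1(C)C=Cc2cc(/C=C/C(=O)c3ccc4c(c3O)C[C@H](C(C)(C)O)O4)ccc2O1 | target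

Total step count: 10. Longest linear sequence: 10 steps (1 to 16; 2 and 14 are purchased).

Steps most likely to fail

**Step 5.**
- What may go wrong: a carbene whose second substituent is only hydrogen may discriminate poorly between the two enantiotopic hydrogens, or coupling of the diazo compound with the carbene may outrun insertion at the hindered methylene.
- The fallback sets out from 1 and comes back to the route at 9. It uses known chemistry only and again turns the aldehyde carbon of 1 into C3.
- 1 is heated with one equivalent of methyl bromoacetate and K2CO3 in DMF (O-alkylation, then intramolecular aldol condensation and dehydration) to give methyl 4-hydroxy-1-benzofuran-2-carboxylate F1.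
- Hydrogenation of the furan C2=C3 bond (H2, Pd/C, MeOH–AcOH) gives racemic methyl 4-hydroxy-2,3-dihydro-1-benzofuran-2-carboxylate F2.
- Preparative chromatography on a chiral stationary phase delivers methyl (2R)-4-hydroxy-2,3-dihydro-1-benzofuran-2-carboxylate F3.
- MeMgBr (4 equiv, THF, −20 °C, cold enough to keep enolisation of the α-aryloxy ester slow) turns the ester into the dimethylcarbinol and reaches 9. The C2 descriptor is unchanged because CO2CH3 and C(CH3)2OH hold the same CIP rank.

**Step 4.**
- What may go wrong: the N-unsubstituted hydrazone may self-condense before or during oxidation, and the electron-rich diazo compound may lose nitrogen on the oxide surface or during filtration.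
- The fallback sets out from 5 and comes back at 7. It replaces oxidation by a Bamford–Stevens elimination.
- 5 is condensed with p-toluenesulfonohydrazide (THF–MeOH, rt) to the stable, crystalline N'-[(E)-2-{2-methyl-2-[(triethylsilyl)oxy]propoxy}-6-{[tri(propan-2-yl)silyl]oxy}benzylidene]-4-methylbenzenesulfonohydrazide F4.
- NaOMe converts it into the sodium salt of this tosylhydrazone F5.
- Warming the salt to about 40 °C with BnEt3NCl as phase-transfer agent expels sulfinate and releases 7 slowly. This can be done in the flask that already holds the rhodium catalyst, so that 7 never accumulates.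

**Step 9.**
- What may go wrong: the doubly activated benzylic alcohol (ortho OH, para O1) may ionise and oligomerise, or the free phenol ring may be oxidised in place of the carbinol.
- The fallback sets out from 11 and comes back at 13. It masks the phenol so that no quinone-methide pathway is open.
- MOMCl and iPr2NEt (CH2Cl2, 0 °C) give (2R)-2-(2-hydroxypropan-2-yl)-4-(methoxymethoxy)-2,3-dihydro-1-benzofuran-5-carbaldehyde F6.
- MeMgBr (2.5 equiv, THF, 0 °C) gives 2-[(2R)-5-(1-hydroxyethyl)-4-(methoxymethoxy)-2,3-dihydro-1-benzofuran-2-yl]propan-2-ol F7.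
- Dess–Martin periodinane buffered with NaHCO3 gives 1-[(2R)-2-(2-hydroxypropan-2-yl)-4-(methoxymethoxy)-2,3-dihydro-1-benzofuran-5-yl]ethan-1-one F8.
- Catalytic HCl in MeOH at rt removes the acetal, which the neighbouring carbonyl makes labile, to give 13.

Further compounds
F1 | step 5 | methyl 4-hydroxy-1-benzofuran-2-carboxylate | COC(=O)c1cc2c(O)cccc2o1
F2 | step 5 | methyl 4-hydroxy-2,3-dihydro-1-benzofuran-2-carboxylate (racemate) | COC(=O)C1Cc2c(O)cccc2O1
F3 | step 5 | methyl (2R)-4-hydroxy-2,3-dihydro-1-benzofuran-2-carboxylate | COC(=O)[C@H]1Cc2c(O)cccc2O1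
F4 | step 4 | N'-[(E)-2-{2-methyl-2-[(triethylsilyl)oxy]propoxy}-6-{[tri(propan-2-yl)silyl]oxy}benzylidene]-4-methylbenzenesulfonohydrazide | Cc1ccc(cc1)S(=O)(=O)N/N=C/c1c(OCC(C)(C)O[Si](CC)(CC)CC)cccc1O[Si](C(C)C)(C(C)C)C(C)C
F5 | step 4 | sodium salt of the tosylhydrazone F4 | [Na+].Cc1ccc(cc1)S(=O)(=O)[N-]/N=C/c1c(OCC(C)(C)O[Si](CC)(CC)CC)cccc1O[Si](C(C)C)(C(C)C)C(C)C
F6 | step 9 | (2R)-2-(2-hydroxypropan-2-yl)-4-(methoxymethoxy)-2,3-dihydro-1-benzofuran-5-carbaldehyde | COCOc1c(C=O)ccc2c1C[C@H](C(C)(C)O)O2
F7 | step 9 | 2-[(2R)-5-(1-hydroxyethyl)-4-(methoxymethoxy)-2,3-dihydro-1-benzofuran-2-yl]propan-2-ol | COCOc1c(C(C)O)ccc2c1C[C@H](C(C)(C)O)O2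
F8 | step 9 | 1-[(2R)-2-(2-hydroxypropan-2-yl)-4-(methoxymethoxy)-2,3-dihydro-1-benzofuran-5-yl]ethan-1-one | COCOc1c(C(C)=O)ccc2c1C[C@H](C(C)(C)O)O2
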